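All runs are simulated for substances that don't exist; scatter was added.

Late in the earlier runs mono adduct stands at 15.7 % in birch and 15.1 % in oak at 50.0 h, so our reckoning rests on these last rows.

in all of them: solid substrate 0.39 M

|  | partner | remark | time |
|---|---|---|---|
| birch | 0.72 equiv | run made earlier |  |
| oak | 1.9 equiv | run made earlier |  |
| winter | 1.00 equiv |  | 2.0 d |
| spring | 2.50 equiv |  | 2.0 d |
| dusk | 3.00 equiv |  | 2.0 d |

- birch (time / h: mono adduct / %, double product / %): 4.00: 0, 1.4; 6.00: 2.6, 1.0; 10.0: 3.1, 0.5; 20.0: 5.3, 1.2; 30.0: 8.8, 4.8; 50.0: 15.7, 10.4
- oak (time / h: mono adduct / %, double product / %): 3.00: 1.6, 1.3; 10.0: 4.2, 0.3; 15.0: 6.4, 5.1; 25.0: 9.4, 8.3; 40.0: 13.5, 13.3; 50.0: 15.1, 15.9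

(readings scatter by 1 percentage point)

- solid substrate is a solid; its amount is given per volume of the solution
- what may be going on: starting material + partner -> mono adduct; partner + mono adduct <-> double product; partner + double product -> over-reaction product; solid substrate <-> starting material
- at the start none of the solid substrate is in solution

* final mono adduct, as a percentage of the solid substrate charged, for each flask in turn (winter, spring, dusk)

First we ask which given numbers have to be known well. Take the partner: from birch to oak it rises by a factor of 2.64, yet the mono adduct read at 50.0 h moves by 0.6 percentage points, less than the 1.4 points scatter of such a difference. Winter lies inside that range of partner, but spring and dusk lie beyond oak, so for them this flatness is an extrapolation. The solid substrate, 0.39 M, is charged as in birch and oak, so it needs no correction. The mono adduct readings of birch and oak at 50.0 h do matter: an error of 1 point in one of them moves our estimate by 0.48 points.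

We therefore replace the curve by its mean, averaging the two readings and dividing by their time:

rate = 0.00308 h⁻¹

This is the mean mono rate, the share of the solid substrate charged that stands as mono adduct, net of what has gone on to double product, per hour of run; we read it from birch and oak as an apparent zero-order rate. Over 48 h it gives:

final mono adduct = 14.8 %

To check the replacement, we take the late slopes, 0.00345 h⁻¹ in birch and 0.00228 h⁻¹ in oak, which lie on either side of the mean. Stepping back the 2.00 h from those readings to the asked time along these slopes instead of the mean shifts the value by 0.074 points in birch and 0.16 points in oak. We commit to 14.8 % for winter, spring and dusk alike.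

The forecast gives 15 %, 14.5 % and 14.2 %, a slight fall where our line is flat: “mono should stay near 15 % and fall slightly with more partner”.

The flasks give 17.2 %, 12.9 % and 11.2 %.

    starting material + partner → mono adduct (k = 0.00250 L mol⁻¹ min⁻¹)
    partner + mono adduct ⇌ double product (K = 5.90 L mol⁻¹, k = 0.00330 L mol⁻¹ min⁻¹)
    partner + double product → over-reaction product (k = 0.00120 L mol⁻¹ min⁻¹)
    solid substrate ⇌ starting material, rate k4*(cs4 - [starting material]) while solid is left; crystals form when [starting material] > cs4 (solubility = 0.190 M, k = 5.60 × 10⁻⁴ min⁻¹)

In winter, mono adduct is made 2.11 times faster than it is used up at 0.864 d, each step taken net. The mean mono rate of winter comes to 0.00358 h⁻¹, above the 0.00308 h⁻¹ we carried. In dusk it comes to 0.00233 h⁻¹, below that value, and at 2.00 d dusk holds over-reaction product at 26.9 % of the solid substrate charged.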